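The constants used here are made up; no experiment stands behind them.

substrate 0.50 M; reagent 2.00 M; free catalyst 25 mM; time 2.0 h

* part of the substrate that has reacted at 2.0 h
* share of the unused reagent that is free and not bound as idle adduct, at 2.0 h

    substrate + free catalyst ⇌ catalyst intermediate A (K1 = 6.04 M⁻¹, k1 = 0.0593 M⁻¹ s⁻¹)
    catalyst intermediate A → catalyst intermediate B (k2 = 0.0188 s⁻¹)
    reagent + catalyst intermediate B ⇌ catalyst intermediate C (K3 = 1.2 M⁻¹, k3 = 0.101 M⁻¹ s⁻¹)
    catalyst intermediate C → by-product + catalyst intermediate D (k4 = 0.0332 s⁻¹)
    catalyst intermediate D ⇌ free catalyst + product (K5 = 0.43 M, k5 = 0.0329 s⁻¹)
    reagent + by-product ⇌ idle adduct, settled at all times (K6 = 0.31 M⁻¹)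

Start from slowness: ask how long one catalyst takes for one cycle. Put the cycle in steady state at the charge concentrations, with no product yet, and add the time spent in each form. Free catalyst waits 51.3 s, counting the returns from catalyst intermediate A. Catalyst intermediate B waits 17.5 s, counting the falls back from catalyst intermediate C. Steps 2, 4 and 5 add 114 s. The sum is the turnover time, the time per cycle at charge concentrations: 183 s.

Now count. The charge asks 20.0 turnovers of each catalyst, and the run offers 39.4, more than the charge asks. That would finish the substrate by 1.01 h.

The weak link is the constant turnover time. Reforge it: the wait of free catalyst grows as substrate falls, and product holds catalyst as catalyst intermediate D, which is product inhibition. Integrating over conversion, with reagent held at charge, the elapsed time is 0.617 h times the logarithm of charged over remaining substrate, plus 0.397 h times the fraction converted. Entering that fraction whole, for a conversion close to the end, gives 92.6%. Unused reagent and by-product together sum to the reagent charge, so the balance of step 6 gives, as an estimate, a free share of 91.1%.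

The forecast says 93% (90% to 95.5%) and 90.9% (90.5% to 91.4%), noting that the rate “slows late in the run as substrate falls and product pulls catalyst back into intermediate D”.

The flask gives 93.0% and 90.9%. In the flask, 1.00 h is the length of 19.7 turnover times, and by then it has used 69.7% of its substrate. The reforged rule, taken at that same time with half of the second term, gives 72.7%.

Take the neighbour with 0.010 M of free catalyst. Its 39.4 turnover times supply 78.9% of the substrate at charge speed. Both prices scale by 2.50, and the same half term gives 62.3%. That neighbour computes to 59.9%.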